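Hypercalin B is cut at the C1–C6 bond of acylphloroglucinol ring A, where C6 carries the benzoyl group and C1 is the enol carbon between C6 and the CH2-bearing C2. C6 is the central carbon of a 1,3-diketone (C5=O and the benzoyl C=O), and the cis tertiary carbinol carbon of cyclopentane ring B is δ to C1, so C1 can be stored as a δ-lactone carbonyl. One base-mediated Claisen cyclisation forms C1–C6, closes ring A and releases the tertiary alcohol, with no protecting group. The precursor is the (S)-limonene-derived cis-fused bicyclic δ-lactone, C-acylated at its α-carbon (C2) by the complete diprenylmalonyl-benzoylacetyl chain, transferred in one piece from an enol lactone.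

Key step: step 12

Labels (not IUPAC locants): C1 = lactone carbonyl of 19; C2 = lactone α-carbon; C3 = ketone; C4 = diprenylated quaternary carbon; C5 = ketone; C6 = CH2 of 19 that becomes the benzoyl-bearing carbon of ring A; C7 = benzoyl carbonyl. Ring A = six-membered trione ring of 20; ring B = cyclopentane.

Assumption: 19 and 20 are drawn as single tautomers; 19 should form as a mixture of keto–enol tautomers and C2 epimers, all of which converge in step 12.

Step 1
Reactants: 1 (S)-limonene
Product: 2 (4S)-limonene 1,2-oxide (both epoxide diastereomers)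
Conditions: mCPBA (1.0 equiv), NaHCO3, CH2Cl2, 0 °C
Reagents that add atoms: mCPBA (3-chloroperbenzoic acid), O=C(OO)c1cccc(Cl)c1
Why: Prilezhaev epoxidation; the electron-richer trisubstituted ring alkene should react ahead of the 1,1-disubstituted isopropenyl alkene, and the two new epoxide stereocentres need no control because both carbons become carbonyl carbons in step 2.

Step 2
Reactants: 2 (4S)-limonene 1,2-oxide
Product: 4 (S)-6-oxo-3-(prop-1-en-2-yl)heptanal, via limonene-1,2-diol 3 (not isolated)
Conditions: H5IO6 (1.2 equiv), THF/H2O, 0 °C to rt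
Reagents that add atoms: water, O
Why: Acidic epoxide hydrolysis to the diol and Malaprade glycol cleavage by periodic acid occur in one flask; the stereocentre inherited from limonene is not involved and the isopropenyl group is inert to periodate.

Step 3
Reactants: 4 (S)-6-oxo-3-(prop-1-en-2-yl)heptanal
Product: 5 (1R,2S,5S)-2-hydroxy-2-methyl-5-(prop-1-en-2-yl)cyclopentane-1-carbaldehyde
Conditions: D-proline (20 mol%), DMSO, rt
Reagents that add atoms: none
Why: Enamine-catalysed intramolecular aldol reaction (5-(enolexo)-exo-trig, proline catalysis) uses only the aldehyde as donor and the methyl ketone as acceptor; the carboxylic acid hydrogen bond to the ketone oxygen should place the new OH cis to CHO, allylic strain in the enamine (matched by the D-catalyst) should place CHO trans to isopropenyl, and this isomer, with CHO trans to both isopropenyl and methyl, is also the expected thermodynamic aldol.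

Step 4
Reactants: 5 (1R,2S,5S)-2-hydroxy-2-methyl-5-(prop-1-en-2-yl)cyclopentane-1-carbaldehyde; 6 methyl (triphenylphosphoranylidene)acetate
Product: 7 methyl (E)-3-[(1R,2S,5S)-2-hydroxy-2-methyl-5-(prop-1-en-2-yl)cyclopentyl]prop-2-enoate
Conditions: 6 (1.3 equiv), CH2Cl2, rt
Reagents that add atoms: none
Why: Wittig olefination with a stabilised ylide under neutral conditions should give the E-enoate without retro-aldol cleavage, dehydration or epimerisation of the β-hydroxy aldehyde; no new stereocentre is formed.

Step 5
Reactants: 7 methyl (E)-3-[(1R,2S,5S)-2-hydroxy-2-methyl-5-(prop-1-en-2-yl)cyclopentyl]prop-2-enoate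
Product: 8 methyl 3-[(1R,2S,5S)-2-hydroxy-2-methyl-5-(prop-1-en-2-yl)cyclopentyl]propanoate
Conditions: Mg turnings (5 equiv), MeOH, 0 °C to rt; aq. NH4Cl
Reagents that add atoms: none
Why: Conjugate reduction by single-electron transfer from Mg in MeOH is specific for the electron-poor enoate alkene, so the isopropenyl alkene and the tertiary alcohol should survive, and methanol as solvent makes ester exchange harmless; no stereocentre is formed.

Step 6
Reactants: 8 methyl 3-[(1R,2S,5S)-2-hydroxy-2-methyl-5-(prop-1-en-2-yl)cyclopentyl]propanoate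
Product: 9 (4aR,5S,7aS)-7a-methyl-5-(prop-1-en-2-yl)hexahydrocyclopenta[b]pyran-2(3H)-one
Conditions: NaH (1.1 equiv), THF, 0 °C to rt; aq. NH4Cl
Reagents that add atoms: none
Why: Base-mediated lactonisation (intramolecular transesterification, 6-exo-trig): the cis tertiary alkoxide attacks the methyl ester and the less basic methoxide leaves, which avoids acid that could ionise the tertiary alcohol; the cis ring fusion follows from the configuration set in step 3.

Step 7
Reactants: 10 dimethyl malonate; 11 prenyl bromide
Product: 13 dimethyl 2,2-bis(3-methylbut-2-en-1-yl)malonate, via dimethyl prenylmalonate 12 (not isolated)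
Conditions: NaH (2.3 equiv), 11 (2.3 equiv), THF/DMF, 0 °C to rt
Reagents that add atoms: none
Why: Double malonic ester alkylation; the soft malonate anion should attack the primary allylic bromide by SN2 (no SN2′ product expected), and the second alkylation follows in the same flask through 12.

Step 8
Reactants: 13 dimethyl 2,2-bis(3-methylbut-2-en-1-yl)malonate
Product: 14 2,2-bis(3-methylbut-2-en-1-yl)malonic acid
Conditions: KOH (6 equiv), EtOH/H2O, reflux; then aq. HCl, 0 °C
Reagents that add atoms: potassium hydroxide, [K+].[OH-]
Why: Saponification of both esters; a disubstituted malonic acid should resist decarboxylation during a cold acidification, and the prenyl alkenes are inert to hydroxide.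

Step 9
Reactants: 14 2,2-bis(3-methylbut-2-en-1-yl)malonic acid
Product: 15 2,2-bis(3-methylbut-2-en-1-yl)malonyl dichloride
Conditions: 1-chloro-N,N,2-trimethylprop-1-en-1-amine (2.3 equiv), CH2Cl2, 0 °C to rt; used directly
Reagents that add atoms: 1-chloro-N,N,2-trimethylprop-1-en-1-amine, CC(C)=C(Cl)N(C)C
Why: Acid chloride formation with an α-chloroenamine is neutral (no HCl is set free), which protects the acid-sensitive prenyl alkenes, and the quaternary α-carbon rules out ketene formation.

Step 10
Reactants: 15 2,2-bis(3-methylbut-2-en-1-yl)malonyl dichloride; 16 acetophenone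
Product: 18 3,3-bis(3-methylbut-2-en-1-yl)-6-phenyl-2H-pyran-2,4(3H)-dione, via keto acid chloride 17 (not isolated)
Conditions: 15 (1.2 equiv), MgBr2·OEt2 (2.5 equiv), i-Pr2NEt (3 equiv), CH2Cl2, 0 °C to rt
Reagents that add atoms: none
Why: Soft-enolisation crossed Claisen acylation (C-selective magnesium enolate of acetophenone) followed by 6-exo-trig O-acylation of the benzoyl enol oxygen by the second acyl chloride, the only ring size open to 17, should give the enol lactone in one flask; no stereocentre is formed.

Step 11
Reactants: 9 (4aR,5S,7aS)-7a-methyl-5-(prop-1-en-2-yl)hexahydrocyclopenta[b]pyran-2(3H)-one; 18 3,3-bis(3-methylbut-2-en-1-yl)-6-phenyl-2H-pyran-2,4(3H)-dione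
Product: 19 (4aR,5S,7aS)-3-[2,2-bis(3-methylbut-2-en-1-yl)-3,5-dioxo-5-phenylpentanoyl]-7a-methyl-5-(prop-1-en-2-yl)hexahydrocyclopenta[b]pyran-2(3H)-one (C2 epimers and enol tautomers)
Conditions: LiN(SiMe3)2 (2.2 equiv), THF, −78 °C; 18 (1.1 equiv), −78 to −40 °C; AcOH, −78 °C
Reagents that add atoms: none
Why: Claisen-type C-acylation of the lactone lithium enolate by an enol lactone (a vinylogous anhydride): attack at its ring carbonyl next to the quaternary carbon expels the stabilised diketonate, so the whole C3–C7 chain is transferred with the diketone already unmasked, while the second equivalent of base holds the product as a dianion that cannot cyclise before the cold acidic quench; the new stereocentre at C2 forms without control and is erased in step 12.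

Step 12
Reactants: 19 (4aR,5S,7aS)-3-[2,2-bis(3-methylbut-2-en-1-yl)-3,5-dioxo-5-phenylpentanoyl]-7a-methyl-5-(prop-1-en-2-yl)hexahydrocyclopenta[b]pyran-2(3H)-one
Product: 20 hypercalin B, 2-benzoyl-3,5-dihydroxy-4-{[(1R,2S,5S)-2-hydroxy-2-methyl-5-(prop-1-en-2-yl)cyclopentyl]methyl}-6,6-bis(3-methylbut-2-en-1-yl)cyclohexa-2,4-dien-1-one
Conditions: DBU (1.1 equiv), MeCN, rt (40 °C if slow); then 1 M HCl
Reagents that add atoms: none
Why: DBU removes a proton from C6, the most acidic site (CH2 between the C5 and benzoyl carbonyls), the diketonate carbon adds to the lactone carbonyl C1, and the tetrahedral intermediate expels the tertiary ring B alkoxide, which is protonated by DBU-H+ while the new ring A triketone is deprotonated at once, the event that makes the otherwise reversible acyl transfer irreversible. The closest known reaction type is the Claisen (Dieckmann-type) cyclisation of 3,5,7-triketo esters to acylphloroglucinols, together with the base-induced rearrangement of enol lactones to cyclic 1,3-diketones; the acyl donor here is a saturated δ-lactone. Ring A closes in the 6-exo-trig mode at C1, the nucleophile being usable as the benzoyl enolate (enolexo) or as the C5 enolate (enolendo), both allowed for a six-membered ring. No stereocentre is created: C2 becomes sp2, and the three ring B stereocentres carry no acidic hydrogen and stay as set in steps 1 to 6. The step needs C- over O-acylation and Claisen over aldol closure: the C5 enolate oxygen can also reach C1 through a six-membered transition state, but the enol lactone it would form is itself an acyl donor that drains into the same triketone enolate, whereas aldol closure of C2 onto the benzoyl carbonyl needs the less acidic C2–H, is reversible and has no comparable sink. One equivalent of a non-nucleophilic base keeps the substrate as the C6 monoanion (a C2,C6 dianion would deactivate the lactone) and avoids retro-Claisen cleavage of the non-enolisable C3–C4–C5 diketone.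

Compound list
1 | (S)-limonene | CC1=CC[C@H](CC1)C(C)=C | starting material
2 | (4S)-limonene 1,2-oxide, (4S)-1-methyl-4-(prop-1-en-2-yl)-7-oxabicyclo[4.1.0]heptane, both epoxide diastereomers | CC12OC1C[C@H](CC2)C(C)=C | intermediate
3 | limonene-1,2-diol, (4S)-1-methyl-4-(prop-1-en-2-yl)cyclohexane-1,2-diol, diol centres not controlled | CC1(O)C(O)C[C@H](CC1)C(C)=C | intermediate
4 | (S)-6-oxo-3-(prop-1-en-2-yl)heptanal | O=CC[C@H](CCC(C)=O)C(C)=C | intermediate
5 | (1R,2S,5S)-2-hydroxy-2-methyl-5-(prop-1-en-2-yl)cyclopentane-1-carbaldehyde (CHO cis to OH, trans to isopropenyl) | C=C(C)[C@H]1CC[C@](C)(O)[C@@H]1C=O | intermediate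
6 | methyl (triphenylphosphoranylidene)acetate | COC(=O)C=P(c1ccccc1)(c1ccccc1)c1ccccc1 | starting material
7 | methyl (E)-3-[(1R,2S,5S)-2-hydroxy-2-methyl-5-(prop-1-en-2-yl)cyclopentyl]prop-2-enoate | C=C(C)[C@H]1CC[C@](C)(O)[C@@H]1/C=C/C(=O)OC | intermediate
8 | methyl 3-[(1R,2S,5S)-2-hydroxy-2-methyl-5-(prop-1-en-2-yl)cyclopentyl]propanoate | C=C(C)[C@H]1CC[C@](C)(O)[C@@H]1CCC(=O)OC | intermediate
9 | (4aR,5S,7aS)-7a-methyl-5-(prop-1-en-2-yl)hexahydrocyclopenta[b]pyran-2(3H)-one (cis-fused δ-lactone) | C=C(C)[C@H]1CC[C@]2(C)OC(=O)CC[C@H]12 | intermediate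
10 | dimethyl malonate | COC(=O)CC(=O)OC | starting material
11 | prenyl bromide (1-bromo-3-methylbut-2-ene) | CC(C)=CCBr | starting material
12 | dimethyl 2-(3-methylbut-2-en-1-yl)malonate | COC(=O)C(CC=C(C)C)C(=O)OC | intermediate
13 | dimethyl 2,2-bis(3-methylbut-2-en-1-yl)malonate | COC(=O)C(CC=C(C)C)(CC=C(C)C)C(=O)OC | intermediate
14 | 2,2-bis(3-methylbut-2-en-1-yl)malonic acid | OC(=O)C(CC=C(C)C)(CC=C(C)C)C(=O)O | intermediate
15 | 2,2-bis(3-methylbut-2-en-1-yl)malonyl dichloride | ClC(=O)C(CC=C(C)C)(CC=C(C)C)C(=O)Cl | intermediate
16 | acetophenone | CC(=O)c1ccccc1 | starting material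
17 | 2,2-bis(3-methylbut-2-en-1-yl)-3,5-dioxo-5-phenylpentanoyl chloride | O=C(Cl)C(CC=C(C)C)(CC=C(C)C)C(=O)CC(=O)c1ccccc1 | intermediate
18 | 3,3-bis(3-methylbut-2-en-1-yl)-6-phenyl-2H-pyran-2,4(3H)-dione (enol lactone) | O=C1OC(c2ccccc2)=CC(=O)C1(CC=C(C)C)CC=C(C)C | intermediate
19 | (4aR,5S,7aS)-3-[2,2-bis(3-methylbut-2-en-1-yl)-3,5-dioxo-5-phenylpentanoyl]-7a-methyl-5-(prop-1-en-2-yl)hexahydrocyclopenta[b]pyran-2(3H)-one (C2 uncontrolled) | C=C(C)[C@H]1CC[C@]2(C)OC(=O)C(C(=O)C(CC=C(C)C)(CC=C(C)C)C(=O)CC(=O)c3ccccc3)C[C@H]12 | intermediate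
20 | hypercalin B | C=C(C)[C@H]1CC[C@](C)(O)[C@@H]1CC1=C(O)C(CC=C(C)C)(CC=C(C)C)C(=O)C(C(=O)c2ccccc2)=C1O | target

Total step count: 12. Longest linear sequence: 8 (steps 1–6, 11, 12); the enol lactone branch (steps 7–10) joins at step 11.

Steps most likely to fail

Step 12. The tetrahedral adduct may revert instead of expelling the hindered tertiary alkoxide, so that slow retro-Claisen fragmentation of the C3–C4–C5 diketone or aldol closure outruns ring A formation. The fallback makes the C2–CH2 bond last by reductive alkylation and sets out from 5 and 11. Commercial 2,4,6-trihydroxybenzophenone should be gem-diprenylated with 11 (NaOMe, MeOH, 0 °C) to 2-benzoyl-3,5-dihydroxy-6,6-bis(3-methylbut-2-en-1-yl)cyclohexa-2,4-dien-1-one F1. Its free ring CH should condense with aldehyde 5 (cat. proline, CH2Cl2) to the Knoevenagel alkylidene trione F2. Diethyl 2,6-dimethyl-1,4-dihydropyridine-3,5-dicarboxylate (Hantzsch ester) should reduce F2 in the same flask by conjugate transfer hydrogenation, and the fallback comes back to the route at 20.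

Step 11. The lithium enolate may add to the ketone or the enol-ether carbon of 18 instead of the hindered ring carbonyl, or proton transfer from the acidic product may stop the acylation halfway. The fallback assembles the chain in two stages without 18 and sets out from 15 and 9. Dichloride 15 should be mono-thioesterified with thiophenol (1 equiv, pyridine, CH2Cl2, −40 °C) to S-phenyl 3-chloro-2,2-bis(3-methylbut-2-en-1-yl)-3-oxopropanethioate F3. The lithium enolate of 9 (LiN(SiMe3)2, THF, −78 °C) should be C-acylated by the acyl chloride of F3 to the α-acyl lactone thioester F4. A soft-enolisation Claisen acylation of 16 by the thioester of F4 (MgBr2·OEt2, i-Pr2NEt, CH2Cl2) should install the benzoylacetyl end, and the fallback comes back at 19.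

Step 3. Facial control at the ketone may be poor, or the aldol may dehydrate or close in the opposite sense (ketone enamine onto the aldehyde). The fallback takes the stereochemistry from an epoxide and sets out from 4. Aldol condensation (piperidine, AcOH, benzene, reflux) should give (R)-2-methyl-5-(prop-1-en-2-yl)cyclopent-1-ene-1-carbaldehyde F5. Weitz–Scheffer epoxidation (H2O2, NaOH, MeOH, 0 °C), expected anti to the isopropenyl group, should give 5-methyl-2-(prop-1-en-2-yl)-6-oxabicyclo[3.1.0]hexane-1-carbaldehyde F6. A Wittig reaction with 6 should give the γ,δ-epoxy enoate methyl (E)-3-[5-methyl-2-(prop-1-en-2-yl)-6-oxabicyclo[3.1.0]hexan-1-yl]prop-2-enoate F7. Formate hydrogenolysis of the vinyl epoxide (Pd2(dba)3·CHCl3, PBu3, HCO2H/Et3N, dioxane) follows: zerovalent palladium ionises the allylic C–O bond with inversion and delivers hydride from the metal face. This should set the ring B methine with the side chain cis to the hydroxyl, and the fallback comes back at 7.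

Further compounds
F1 | step 12 | 2-benzoyl-3,5-dihydroxy-6,6-bis(3-methylbut-2-en-1-yl)cyclohexa-2,4-dien-1-one | O=C(c1ccccc1)C1=C(O)C=C(O)C(CC=C(C)C)(CC=C(C)C)C1=O
F2 | step 12 | Knoevenagel alkylidene trione from F1 and 5 (alkene geometry not controlled) | C=C(C)[C@H]1CC[C@](C)(O)[C@@H]1C=C1C(=O)C(CC=C(C)C)(CC=C(C)C)C(=O)C(C(=O)c2ccccc2)=C1O
F3 | step 11 | S-phenyl 3-chloro-2,2-bis(3-methylbut-2-en-1-yl)-3-oxopropanethioate | O=C(Cl)C(CC=C(C)C)(CC=C(C)C)C(=O)Sc1ccccc1
F4 | step 11 | S-phenyl 3-[(4aR,5S,7aS)-7a-methyl-2-oxo-5-(prop-1-en-2-yl)octahydrocyclopenta[b]pyran-3-yl]-2,2-bis(3-methylbut-2-en-1-yl)-3-oxopropanethioate (C3 of the lactone uncontrolled) | C=C(C)[C@H]1CC[C@]2(C)OC(=O)C(C(=O)C(CC=C(C)C)(CC=C(C)C)C(=O)Sc3ccccc3)C[C@H]12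
F5 | step 3 | (R)-2-methyl-5-(prop-1-en-2-yl)cyclopent-1-ene-1-carbaldehyde | CC1=C(C=O)[C@H](CC1)C(C)=C
F6 | step 3 | 5-methyl-2-(prop-1-en-2-yl)-6-oxabicyclo[3.1.0]hexane-1-carbaldehyde, epoxide oxygen trans to isopropenyl | C=C(C)[C@H]1CC[C@]2(C)O[C@]12C=O
F7 | step 3 | methyl (E)-3-[5-methyl-2-(prop-1-en-2-yl)-6-oxabicyclo[3.1.0]hexan-1-yl]prop-2-enoate, epoxide oxygen trans to isopropenyl | C=C(C)[C@H]1CC[C@]2(C)O[C@]12/C=C/C(=O)OC
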